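The route rests on cutting the bond between C2 of dihydropyranone ring C and C1' of ring B. C2 carries ring oxygen O1 and stands trans to the C3 hydroxyl, which is the retron of an anti opening of a chromone 2,3-epoxide. C1' lies ortho to the 2'-OH of ring B, whose para position is blocked by cyclohexene ring D. In one strain-releasing operation, the unfunctionalised para-substituted phenol of the enantiopure all-trans Diels–Alder adduct opens a (2R,3R)-7-acetoxychromone epoxide at C2. The C–C bond forms, C2 is set and the C3 hydroxyl is unveiled. The phenol comes from a chiral borate-catalysed exo Diels–Alder reaction of a 2'-hydroxychalcone with an aryl diene.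

Key step: step 12

Assumption: the ligand enantiomers written in step 8, (S)-VANOL, and in step 11, (S,S)-salen, follow the closest analogies; should either induce the opposite sense, its mirror image is used and nothing else changes.

Numbering used:
- Ring A is the benzo ring of the chromanone.
- Ring C is O1, C2, C3, C4.
- Ring B is C1' (on C2) to C6', with 2'-OH and ring D on C5'.
- Ring D is C1 (methyl-bearing alkene carbon), C2 (=CH), C3 (bears ring B), C4 (bears the acyl group), C5 (bears the resorcinol ring), C6 (CH2).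

Step 1
Reactants: 1 2,4-dihydroxyacetophenone; 2 3-methylbut-2-enal
Product: 3 1-(5-hydroxy-2,2-dimethyl-2H-chromen-6-yl)ethanone
Conditions: ethylenediammonium diacetate (20 mol %), xylene, reflux
Reagents that add atoms: none
Why: Knoevenagel-type condensation of the iminium-activated enal at C3 of the resorcinol followed by 6π oxa-electrocyclisation of the ortho-quinone methide; the 2-OH is held in a hydrogen bond to the acetyl group, so the pyran should close on the 4-OH and give the 5-hydroxy-6-acetyl isomer.

Step 2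
Reactants: 4 2,4-dihydroxybenzaldehyde
Product: 5 2,4-bis(methoxymethoxy)benzaldehyde
Conditions: NaH, MOMCl, DMF, 0 °C to rt
Reagents that add atoms: chloromethyl methyl ether (MOMCl), COCCl
Why: Williamson-type O-alkylation of both phenoxides; full deprotonation with NaH also brings the hydrogen-bonded 2-OH to reaction, and the acetals will survive the alkali of step 3.

Step 3
Reactants: 3 1-(5-hydroxy-2,2-dimethyl-2H-chromen-6-yl)ethanone; 5 2,4-bis(methoxymethoxy)benzaldehyde
Product: 6 (E)-3-[2,4-bis(methoxymethoxy)phenyl]-1-(5-hydroxy-2,2-dimethyl-2H-chromen-6-yl)prop-2-en-1-one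
Conditions: KOH, EtOH, rt; then 1 M HCl to pH 5
Reagents that add atoms: none
Why: Claisen–Schmidt condensation; the aldehyde cannot enolise, E1cB loss of water gives the conjugated E enone, and the MOM ethers and the chromene are inert to alkali.

Step 4
Reactants: 6 bis-MOM chalcone
Product: 7 (E)-3-(2,4-dihydroxyphenyl)-1-(5-hydroxy-2,2-dimethyl-2H-chromen-6-yl)prop-2-en-1-one
Conditions: HCl (cat.), MeOH, 45 °C, dark
Reagents that add atoms: none
Why: Acid-catalysed transacetalisation to methanol frees both phenols under conditions mild enough for the 2,2-dimethylchromene, and exclusion of light keeps the E enone from isomerising and closing to a benzopyrylium salt.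

Step 5
Reactants: 7 chalcone triol
Product: 8 (E)-3-(2,4-diacetoxyphenyl)-1-(5-hydroxy-2,2-dimethyl-2H-chromen-6-yl)prop-2-en-1-one
Conditions: Ac2O (2.2 equiv), pyridine, CH2Cl2, 0 °C
Reagents that add atoms: acetic anhydride, CC(=O)OC(C)=O
Why: Selective O-acylation: the two resorcinol hydroxyls acylate quickly whereas the phenol hydrogen-bonded to the ketone stays free, which keeps the boron-binding site for step 8 and turns the resorcinol ring into a poor Friedel–Crafts partner for step 12.

Step 6
Reactants: 9 (E)-4-(4-hydroxyphenyl)but-3-en-2-one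
Product: 10 (E)-4-[4-(tert-butyldimethylsilyloxy)phenyl]but-3-en-2-one
Conditions: TBSCl, imidazole, DMF, rt
Reagents that add atoms: tert-butyldimethylsilyl chloride, CC(C)(C)[Si](C)(C)Cl
Why: Imidazole-promoted silylation installs a phenol mask that is orthogonal to the aryl acetates of the dienophile.

Step 7
Reactants: 10 silylated enone
Product: 11 (E)-tert-butyldimethyl[4-(3-methylbuta-1,3-dien-1-yl)phenoxy]silane
Conditions: Ph3PCH3Br, n-BuLi, THF, 0 °C; then 10, 0 °C to rt
Reagents that add atoms: methyltriphenylphosphonium bromide, C[P+](c1ccccc1)(c1ccccc1)c1ccccc1.[Br-]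
Why: Wittig methylenation; the non-stabilised ylide adds 1,2 to the enone and the E styrenyl double bond is untouched.

Step 8
Reactants: 8 diacetoxy 2'-hydroxychalcone; 11 aryl diene
Product: 12 [(1R,2R,6S)-6-(2,4-diacetoxyphenyl)-2-[4-(tert-butyldimethylsilyloxy)phenyl]-4-methylcyclohex-3-en-1-yl](5-hydroxy-2,2-dimethyl-2H-chromen-6-yl)methanone (exo, all-trans adduct; ring D 3R,4R,5S)
Conditions: (S)-VANOL (20 mol %), B(OPh)3 (20 mol %), 4 Å MS, PhCF3, rt
Reagents that add atoms: none
Why: Asymmetric Diels–Alder cycloaddition of a 2'-hydroxychalcone activated as its chiral borate chelate: phenol and ketone of 8 bind boron, the vaulted ligand shields one enone face and disfavours the endo approach of the aryl diene, so the exo adduct with all three ring D stereocentres (3R,4R,5S) should predominate with ortho-rule regiochemistry (diene CH2 to the β-carbon), and the endo isomer is removed by chromatography.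

Step 9
Reactants: 12 silylated exo adduct
Product: 13 [(1R,2R,6S)-6-(2,4-diacetoxyphenyl)-2-(4-hydroxyphenyl)-4-methylcyclohex-3-en-1-yl](5-hydroxy-2,2-dimethyl-2H-chromen-6-yl)methanone
Conditions: TBAF, AcOH (1:1), THF, 0 °C
Reagents that add atoms: none
Why: Fluoride-induced cleavage of the aryl silyl ether; buffering with acetic acid protonates the phenoxide as it forms, so acetyl migration or loss should not occur.

Step 10
Reactants: 14 7-hydroxy-4H-chromen-4-one
Product: 15 4-oxo-4H-chromen-7-yl acetate
Conditions: Ac2O, pyridine, CH2Cl2, rt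
Reagents that add atoms: acetic anhydride, CC(=O)OC(C)=O
Why: O-acylation of the only hydroxyl; the acetate lowers the donor strength of ring A, which should make the later epoxide easier to handle, and it leaves together with the other acetates in step 13.

Step 11
Reactants: 15 7-acetoxychromone
Product: 16 (2R,3R)-7-acetoxy-2,3-epoxychroman-4-one
Conditions: (S,S)-(salen)MnCl (5 mol %; salen = N,N'-bis(3,5-di-tert-butylsalicylidene)cyclohexane-1,2-diamine dianion), DMDO in acetone, CH2Cl2, −20 °C; filtration through Celite, used without chromatography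
Reagents that add atoms: dimethyldioxirane (DMDO), CC1(C)OO1
Why: Jacobsen–Katsuki epoxidation with DMDO as anhydrous neutral terminal oxidant, a combination established on 3-arylchromones: the oxo-manganese species transfers oxygen by side-on approach to one face of the ring-locked cis C2=C3 bond, which sets C2 and C3 together (both R), while the water-free medium spares the aryl acetate and the labile acetal-type oxirane.

Step 12
Reactants: 13 phenol of the exo adduct; 16 (2R,3R)-7-acetoxy-2,3-epoxychroman-4-one
Product: 18 (2R,3R)-7-acetoxy-3-hydroxy-2-{2-hydroxy-5-[(1R,5S,6R)-5-(2,4-diacetoxyphenyl)-6-(5-hydroxy-2,2-dimethyl-2H-chromene-6-carbonyl)-3-methylcyclohex-2-en-1-yl]phenyl}chroman-4-one, via O-aryl acetal 17 (not isolated)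
Conditions: Sc(OTf)3 (20 mol %), 4 Å MS, CH2Cl2, −78 °C, slow addition of 16 (1.5 equiv), then warming to −10 °C
Reagents that add atoms: none
Why: Proposed new method: Sc(OTf)3 binds the oxirane oxygen of 16, and the strained C2–O bond, the acetal-type bond flanked by O1, ionises toward an aryloxycarbenium ion that the only free non-chelated phenol of 13 first captures at oxygen to give acetal 17; on warming 17 re-ionises, the scandium phenolate recombines through its ortho carbon, and rearomatisation makes the C–C bond irreversible while the released proton frees the C3 alkoxide and the catalyst. The closest known reaction types are the O-to-C glycoside rearrangement of phenols with glycosyl donors (1,2-anhydro sugars included), the ortho-selective Friedel–Crafts opening of aryl epoxides by phenols or aryl borates, and the C2 solvolysis of chromone and isoflavone epoxides by alcohols. No ring is closed; the oxirane is opened and its strain pays for the passage through the arenium stage. C3 keeps its C–O bond and hence the R configuration from step 11, and C2 is set by attack anti to the C3–O–Sc substituent (inversion, 2,3-trans, 2R), a cis isomer being correctable under the same conditions through reversible opening of ring C to the ortho-quinone methide of ring B, since the diequatorial trans isomer is the more stable. Site selectivity rests on the substrate: the para position of ring B is blocked by ring D, its two ortho positions are equivalent through rotation about the C3–aryl bond, the resorcinol ring is deactivated as its diacetate, and the chromene phenol is tied up in the hydrogen bond to its ketone. Slow addition of 16 and the absence of base are meant to hold back isomerisation of the oxirane and a second alkylation.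

Step 13
Reactants: 18 coupled triacetate
Product: 19 (2R,3R)-3,7-dihydroxy-2-{2-hydroxy-5-[(1R,5S,6R)-5-(2,4-dihydroxyphenyl)-6-(5-hydroxy-2,2-dimethyl-2H-chromene-6-carbonyl)-3-methylcyclohex-2-en-1-yl]phenyl}chroman-4-one (target)
Conditions: NH4OAc, MeOH/H2O (4:1), rt, argon
Reagents that add atoms: none
Why: Neutral ammonium acetate-catalysed hydrolysis is selective for aryl acetates, and the absence of strong base or acid should leave C2 and C3 of ring C, the enolisable C4 of ring D and the chromene untouched.

Compound list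
1 | 2,4-dihydroxyacetophenone | CC(=O)c1ccc(O)cc1O | starting material
2 | 3-methylbut-2-enal | CC(C)=CC=O | starting material
3 | 1-(5-hydroxy-2,2-dimethyl-2H-chromen-6-yl)ethanone | CC(=O)c1ccc2c(c1O)C=CC(C)(C)O2 | intermediate
4 | 2,4-dihydroxybenzaldehyde | O=Cc1ccc(O)cc1O | starting material
5 | 2,4-bis(methoxymethoxy)benzaldehyde | COCOc1ccc(C=O)c(OCOC)c1 | intermediate
6 | (E)-bis-MOM chalcone | COCOc1ccc(/C=C/C(=O)c2ccc3c(c2O)C=CC(C)(C)O3)c(OCOC)c1 | intermediate
7 | (E)-chalcone triol | Oc1ccc(/C=C/C(=O)c2ccc3c(c2O)C=CC(C)(C)O3)c(O)c1 | intermediate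
8 | (E)-diacetoxy 2'-hydroxychalcone | CC(=O)Oc1ccc(/C=C/C(=O)c2ccc3c(c2O)C=CC(C)(C)O3)c(OC(C)=O)c1 | intermediate
9 | (E)-4-(4-hydroxyphenyl)but-3-en-2-one | CC(=O)/C=C/c1ccc(O)cc1 | starting material
10 | (E)-4-[4-(tert-butyldimethylsilyloxy)phenyl]but-3-en-2-one | CC(=O)/C=C/c1ccc(O[Si](C)(C)C(C)(C)C)cc1 | intermediate
11 | (E)-tert-butyldimethyl[4-(3-methylbuta-1,3-dien-1-yl)phenoxy]silane | C=C(C)/C=C/c1ccc(O[Si](C)(C)C(C)(C)C)cc1 | intermediate
12 | silylated exo adduct, ring D 3R,4R,5S | CC1=C[C@@H](c2ccc(O[Si](C)(C)C(C)(C)C)cc2)[C@H](C(=O)c2ccc3c(c2O)C=CC(C)(C)O3)[C@@H](c2ccc(OC(C)=O)cc2OC(C)=O)C1 | intermediate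
13 | phenol of the exo adduct, ring D 3R,4R,5S | CC1=C[C@@H](c2ccc(O)cc2)[C@H](C(=O)c2ccc3c(c2O)C=CC(C)(C)O3)[C@@H](c2ccc(OC(C)=O)cc2OC(C)=O)C1 | intermediate
14 | 7-hydroxy-4H-chromen-4-one | O=c1ccoc2cc(O)ccc12 | starting material
15 | 4-oxo-4H-chromen-7-yl acetate | CC(=O)Oc1ccc2c(=O)ccoc2c1 | intermediate
16 | (2R,3R)-7-acetoxy-2,3-epoxychroman-4-one | CC(=O)Oc1ccc2c(c1)O[C@H]1O[C@H]1C2=O | intermediate
17 | (2S,3R)-2,3-trans 2-aryloxy-3-hydroxychroman-4-one (O-aryl acetal of 13 and 16) | CC1=C[C@@H](c2ccc(O[C@H]3Oc4cc(OC(C)=O)ccc4C(=O)[C@@H]3O)cc2)[C@H](C(=O)c2ccc3c(c2O)C=CC(C)(C)O3)[C@@H](c2ccc(OC(C)=O)cc2OC(C)=O)C1 | intermediate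
18 | coupled (2R,3R)-dihydroflavonol triacetate | CC1=C[C@@H](c2ccc(O)c([C@H]3Oc4cc(OC(C)=O)ccc4C(=O)[C@@H]3O)c2)[C@H](C(=O)c2ccc3c(c2O)C=CC(C)(C)O3)[C@@H](c2ccc(OC(C)=O)cc2OC(C)=O)C1 | intermediate
19 | CNP0204112.1 | CC1=C[C@@H](c2ccc(O)c([C@H]3Oc4cc(O)ccc4C(=O)[C@@H]3O)c2)[C@H](C(=O)c2ccc3c(c2O)C=CC(C)(C)O3)[C@@H](c2ccc(O)cc2O)C1 | target

Total step count: 13.
Longest linear sequence: 8 steps (steps 1, 3, 4, 5, 8, 9, 12, 13).

Steps most likely to fail

1. Step 12.
- Risk: isomerisation of the oxirane (proton loss from C3 or a 1,2-hydride shift) may outrun C-arylation. The reaction may stall at the O-alkylation stage, or the chromene alkene may compete as the nucleophile.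
- Fallback: known chemistry that forms the same C2–C1' bond by asymmetric conjugate addition. It sets out from 9 (with 8 and 15 as partners) and comes back at 18.
- Diene: ortho-bromination of 9 (NBS, MeCN, 0 °C) should give (E)-4-(3-bromo-4-hydroxyphenyl)but-3-en-2-one F1. Silylation as in step 6 gives the TBS ether F2, and Wittig methylenation as in step 7 gives the bromodiene F3.
- Boron partner: the Diels–Alder reaction of F3 with 8 under the conditions of step 8 gives the bromo exo adduct F4. Miyaura borylation (B2pin2, PdCl2(dppf), KOAc, dioxane, 80 °C) gives the pinacol boronate F5. NaIO4/NH4OAc in aqueous acetone gives the boronic acid F6.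
- Coupling: enantioselective palladium-catalysed conjugate addition of F6 to chromone 15 should give the (2S)-flavanone F7. Conditions are Pd(OCOCF3)2, the enantiomer of 4-tert-butyl-2-(pyridin-2-yl)oxazoline that delivers 2S, NH4PF6, H2O, ClCH2CH2Cl, 60 °C.
- Hydroxylation: TMSOTf/Et3N gives the bis-TMS silyl enol ether F8. Rubottom oxidation (DMDO, 1 equiv, −78 °C, attack anti to the C2 aryl group, mild acid work-up) gives the 2'-O-TBS trans-dihydroflavonol F9. TBAF/AcOH as in step 9 returns to 18.

2. Step 11.
- Risk: low conversion of the push–pull alkene, insufficient facial selectivity, or decomposition of the oxirane on handling.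
- Fallback: this sets out from 15 and comes back at 18. Uncatalysed epoxidation with DMDO alone gives the racemate, 16 together with its enantiomer, (2S,3S)-epoxide F10.
- Resolution: coupling of the racemate with enantiopure 13 under the conditions of step 12 uses 13 as the resolving partner. F10 passes through the diastereomeric O-aryl acetal F11 to the (2S,3S)-diastereomer of the triacetate F12, which is separated from 18 by preparative HPLC.

3. Step 8.
- Risk: poor exo/endo or facial selectivity, or slow catalyst turnover because the product binds boron.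
- Fallback: this sets out from 8 and 11 and comes back at 12, replacing catalyst control by resolution.
- Sequence: the cycloaddition is run racemically with silica-supported silver nanoparticles (Ag/SiO2, zerovalent silver) in CH2Cl2 at 50 °C. The exo isomer is separated from the endo isomer by chromatography. The racemate is then resolved by preparative chiral SFC into 12 and the enantiomeric exo adduct F13.

Further compounds
F1 | step 12 | (E)-4-(3-bromo-4-hydroxyphenyl)but-3-en-2-one | CC(=O)/C=C/c1ccc(O)c(Br)c1
F2 | step 12 | (E)-4-[3-bromo-4-(tert-butyldimethylsilyloxy)phenyl]but-3-en-2-one | CC(=O)/C=C/c1ccc(O[Si](C)(C)C(C)(C)C)c(Br)c1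
F3 | step 12 | (E)-[2-bromo-4-(3-methylbuta-1,3-dien-1-yl)phenoxy](tert-butyl)dimethylsilane | C=C(C)/C=C/c1ccc(O[Si](C)(C)C(C)(C)C)c(Br)c1
F4 | step 12 | bromo exo adduct, ring D 3R,4R,5S | CC1=C[C@@H](c2ccc(O[Si](C)(C)C(C)(C)C)c(Br)c2)[C@H](C(=O)c2ccc3c(c2O)C=CC(C)(C)O3)[C@@H](c2ccc(OC(C)=O)cc2OC(C)=O)C1
F5 | step 12 | pinacol boronate of the exo adduct | CC1=C[C@@H](c2ccc(O[Si](C)(C)C(C)(C)C)c(B3OC(C)(C)C(C)(C)O3)c2)[C@H](C(=O)c2ccc3c(c2O)C=CC(C)(C)O3)[C@@H](c2ccc(OC(C)=O)cc2OC(C)=O)C1
F6 | step 12 | boronic acid of the exo adduct | CC1=C[C@@H](c2ccc(O[Si](C)(C)C(C)(C)C)c(B(O)O)c2)[C@H](C(=O)c2ccc3c(c2O)C=CC(C)(C)O3)[C@@H](c2ccc(OC(C)=O)cc2OC(C)=O)C1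
F7 | step 12 | (2S)-flavanone | CC1=C[C@@H](c2ccc(O[Si](C)(C)C(C)(C)C)c([C@H]3Oc4cc(OC(C)=O)ccc4C(=O)C3)c2)[C@H](C(=O)c2ccc3c(c2O)C=CC(C)(C)O3)[C@@H](c2ccc(OC(C)=O)cc2OC(C)=O)C1
F8 | step 12 | bis-TMS silyl enol ether of the (2S)-flavanone | CC1=C[C@@H](c2ccc(O[Si](C)(C)C(C)(C)C)c([C@H]3Oc4cc(OC(C)=O)ccc4C(O[Si](C)(C)C)=C3)c2)[C@H](C(=O)c2ccc3c(c2O[Si](C)(C)C)C=CC(C)(C)O3)[C@@H](c2ccc(OC(C)=O)cc2OC(C)=O)C1
F9 | step 12 | 2'-O-TBS (2R,3R)-dihydroflavonol triacetate | CC1=C[C@@H](c2ccc(O[Si](C)(C)C(C)(C)C)c([C@H]3Oc4cc(OC(C)=O)ccc4C(=O)[C@@H]3O)c2)[C@H](C(=O)c2ccc3c(c2O)C=CC(C)(C)O3)[C@@H](c2ccc(OC(C)=O)cc2OC(C)=O)C1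
F10 | step 11 | (2S,3S)-7-acetoxy-2,3-epoxychroman-4-one | CC(=O)Oc1ccc2c(c1)O[C@@H]1O[C@@H]1C2=O
F11 | step 11 | diastereomeric (2R,3S) O-aryl acetal | CC1=C[C@@H](c2ccc(O[C@@H]3Oc4cc(OC(C)=O)ccc4C(=O)[C@H]3O)cc2)[C@H](C(=O)c2ccc3c(c2O)C=CC(C)(C)O3)[C@@H](c2ccc(OC(C)=O)cc2OC(C)=O)C1
F12 | step 11 | (2S,3S)-diastereomer of the coupled triacetate | CC1=C[C@@H](c2ccc(O)c([C@@H]3Oc4cc(OC(C)=O)ccc4C(=O)[C@H]3O)c2)[C@H](C(=O)c2ccc3c(c2O)C=CC(C)(C)O3)[C@@H](c2ccc(OC(C)=O)cc2OC(C)=O)C1
F13 | step 8 | enantiomeric silylated exo adduct, ring D 3S,4S,5R | CC1=C[C@H](c2ccc(O[Si](C)(C)C(C)(C)C)cc2)[C@@H](C(=O)c2ccc3c(c2O)C=CC(C)(C)O3)[C@H](c2ccc(OC(C)=O)cc2OC(C)=O)C1
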